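C1H2–C2H–C6H–C7H(i-Pr)–C8H(O-acyl)–C9H2–C10(CH3)(OH) is the seven-membered ring and C2–C3–C4(CH3)–C5H2–C6 the five-membered ring; α is the face of the C8 and C10 oxygens, the C7 isopropyl group, C6–H and the oxirane oxygen, β the face of C2–H and the C10 methyl group.
The C3–C4 oxirane is taken back to a C3=C4 alkene (epoxidation directed by the α C10–OH), and that alkene to a 2-methylcyclopent-2-enone (C3=O, C4=C5) by reductive 1,3-transposition; the plan rests on this cyclopentenone, whose C5–C6 bond lies next to the isopropyl-bearing C7.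
The C5–C6 bond is cut by a silicon-directed Nazarov cyclisation of a cycloheptenyl (E)-1-methyl-2-(trimethylsilyl)vinyl ketone, in which C7 steers the conrotation and silicon fixes the alkene at C4=C5.
The dienone comes from a C2-formylcycloheptene and 1-(trimethylsilyl)propyne (C3–C4 bond, titanium-mediated); the C2=C6 cycloheptene from ring-closing metathesis of a 2-methylidene aldehyde; C7/C8 from an (E)-selective Brown allylboration; C10 from (R)-linalool.
Ring order: seven-membered ring (step 8), five-membered ring (step 11), oxirane (step 17); the isovanillate is attached at C8 as its O-benzyl ether and freed last.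

Key step: step 11

Step 1
Reactants: 1 (R)-linalool
Product: 2 (3R)-3,7-dimethyl-3-(triethylsilyloxy)octa-1,6-diene
Conditions: TESOTf, 2,6-lutidine, CH2Cl2, −78 → 0 °C
Reagents that add atoms: triethylsilyl triflate CC[Si](CC)(CC)OS(=O)(=O)C(F)(F)F
Why: Silyl ether protection of the tertiary alcohol with a silyl triflate and a hindered pyridine base is general and leaves the linalool stereocentre, which becomes C10, untouched.

Step 2
Reactants: 2 (3R)-3,7-dimethyl-3-(triethylsilyloxy)octa-1,6-diene
Product: 4 (3R)-3,7-dimethyl-3-(triethylsilyloxy)oct-6-en-1-ol, via B-alkyl-9-BBN adduct 3 (not isolated)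
Conditions: 9-BBN, THF, 0 °C → rt; then NaOH, H2O2, 0 °C
Reagents that add atoms: hydrogen peroxide OO
Why: Anti-Markovnikov hydroboration–oxidation with 9-BBN should take the monosubstituted vinyl group far faster than the trisubstituted alkene and turns it into the C9–C8 hydroxyethyl arm without touching C10.

Step 3
Reactants: 4 (3R)-3,7-dimethyl-3-(triethylsilyloxy)oct-6-en-1-ol
Product: 5 (3R)-3,7-dimethyl-3-(triethylsilyloxy)oct-6-enal
Conditions: Dess–Martin periodinane, NaHCO3, CH2Cl2, 0 °C → rt
Reagents that add atoms: none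
Why: Dess–Martin oxidation of the primary alcohol under bicarbonate buffering gives the C8 aldehyde under conditions too mild for β-elimination of the tertiary silyloxy group.

Step 4
Reactants: 5 (3R)-3,7-dimethyl-3-(triethylsilyloxy)oct-6-enal; 6 trans-4-methylpent-2-ene; 7 (−)-B-methoxydiisopinocampheylborane (from (+)-α-pinene)
Product: 10 (3S,4R,6R)-6,10-dimethyl-3-(propan-2-yl)-6-(triethylsilyloxy)undeca-1,9-dien-4-ol, via (E)-allylpotassium 8 (not isolated), via (E)-allylborane 9 (not isolated)
Conditions: 6, n-BuLi, KOt-Bu, THF, −78 → −45 °C, 15 min, then −78 °C; 7, −78 °C; BF3·OEt2; 5, −78 °C; then NaOH, H2O2, rt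
Reagents that add atoms: none
Why: Brown allylboration, in which Schlosser-base metalation of 6 at its methyl group and trapping on boron give the (E)-γ-isopropylallylborane 9, which adds through a chair Zimmerman–Traxler transition state so that the E geometry sets C7–iPr anti to C8–OH in the zigzag chain (cis on the later ring) and the isopinocampheyl groups from (+)-α-pinene direct attack to the Si face of the aldehyde to give 4R (C8) by reagent control over the remote C10 centre.

Step 5
Reactants: 10 (3S,4R,6R)-6,10-dimethyl-3-(propan-2-yl)-6-(triethylsilyloxy)undeca-1,9-dien-4-ol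
Product: 11 (3S,4R,6R)-4-(tert-butyldimethylsilyloxy)-6,10-dimethyl-3-(propan-2-yl)-6-(triethylsilyloxy)undeca-1,9-diene
Conditions: TBSOTf, 2,6-lutidine, CH2Cl2, 0 °C → rt
Reagents that add atoms: tert-butyldimethylsilyl triflate CC(C)(C)[Si](C)(C)OS(=O)(=O)C(F)(F)F
Why: Silyl triflate silylation protects the hindered C8 alcohol as a robust TBS ether meant to survive the Lewis acid of step 11, with no stereocentre affected.

Step 6
Reactants: 11 (3S,4R,6R)-4-(tert-butyldimethylsilyloxy)-6,10-dimethyl-3-(propan-2-yl)-6-(triethylsilyloxy)undeca-1,9-diene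
Product: 12 (4R,6R,7S)-6-(tert-butyldimethylsilyloxy)-4-methyl-7-(propan-2-yl)-4-(triethylsilyloxy)non-8-enal
Conditions: O3, CH2Cl2/MeOH, pyridine, Sudan Red 7B, −78 °C, stopped at the colour change; then PPh3, −78 °C → rt
Reagents that add atoms: ozone [O-][O+]=O
Why: Ozonolysis with reductive work-up, stopped at the dye end-point, is expected to cleave the electron-rich trisubstituted alkene in preference to the hindered monosubstituted vinyl group and so releases the C3 aldehyde.

Step 7
Reactants: 12 (4R,6R,7S)-6-(tert-butyldimethylsilyloxy)-4-methyl-7-(propan-2-yl)-4-(triethylsilyloxy)non-8-enal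
Product: 13 (4R,6R,7S)-6-(tert-butyldimethylsilyloxy)-4-methyl-2-methylidene-7-(propan-2-yl)-4-(triethylsilyloxy)non-8-enal
Conditions: 37% aq. CH2O, pyrrolidine (10 mol %), propionic acid (10 mol %), i-PrOH, 45 °C
Reagents that add atoms: formaldehyde C=O
Why: Amine-catalysed Mannich condensation with formaldehyde followed by elimination (α-methylenation of an aldehyde) converts the C2 methylene into the 2-methylidene aldehyde, and the mild catalytic conditions leave both silyl ethers in place.

Step 8
Reactants: 13 (4R,6R,7S)-6-(tert-butyldimethylsilyloxy)-4-methyl-2-methylidene-7-(propan-2-yl)-4-(triethylsilyloxy)non-8-enal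
Product: 14 (3S,4R,6R)-4-(tert-butyldimethylsilyloxy)-6-methyl-3-(propan-2-yl)-6-(triethylsilyloxy)cyclohept-1-ene-1-carbaldehyde
Conditions: second-generation Grubbs catalyst (H2IMes)(PCy3)Cl2Ru=CHPh (10 mol %), PhMe (0.003 M), 80 °C
Reagents that add atoms: none
Why: Ring-closing olefin metathesis, initiated at the monosubstituted C6 vinyl group and closed onto the 1,1-disubstituted enal methylidene, should form the trisubstituted C2=C6 alkene of the seven-membered ring with loss of ethylene, favoured by the quaternary C10 in the tether and by high dilution.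

Step 9
Reactants: 14 (3S,4R,6R)-4-(tert-butyldimethylsilyloxy)-6-methyl-3-(propan-2-yl)-6-(triethylsilyloxy)cyclohept-1-ene-1-carbaldehyde; 15 1-(trimethylsilyl)propyne
Product: 18 (E)-1-[(3S,4R,6R)-4-(tert-butyldimethylsilyloxy)-6-methyl-3-(propan-2-yl)-6-(triethylsilyloxy)cyclohept-1-en-1-yl]-2-methyl-3-(trimethylsilyl)prop-2-en-1-ol (both carbinol epimers), via titanacyclopropene 16 (not isolated), via oxatitanacyclopentene 17 (not isolated)
Conditions: 15, Ti(Oi-Pr)4, i-PrMgCl (2 equiv per Ti), Et2O, −78 → −50 °C, 2 h; then 14, −78 → −40 °C; then H2O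
Reagents that add atoms: none
Why: Titanium alkoxide-mediated reductive coupling of a silylalkyne with an aldehyde, in which the titanacyclopropene 16 formed from divalent titanium inserts the aldehyde C=O by 1,2-addition at the alkyne carbon remote from silicon (titanium stays on the silicon-bearing carbon) and protonolysis of that Ti–C bond with retention leaves H cis to C3 and hence the (E)-1-methyl-2-silylvinyl geometry, while the new carbinol centre is removed in step 10.

Step 10
Reactants: 18 (E)-dienol (both carbinol epimers)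
Product: 19 (E)-1-[(3S,4R,6R)-4-(tert-butyldimethylsilyloxy)-6-methyl-3-(propan-2-yl)-6-(triethylsilyloxy)cyclohept-1-en-1-yl]-2-methyl-3-(trimethylsilyl)prop-2-en-1-one
Conditions: Dess–Martin periodinane, NaHCO3, CH2Cl2, 0 °C → rt
Reagents that add atoms: none
Why: Dess–Martin oxidation of the doubly allylic alcohol gives the cross-conjugated dienone without acid that could protodesilylate the vinylsilane or isomerise its E geometry.

Step 11
Reactants: 19 cycloheptenyl (E)-1-methyl-2-(trimethylsilyl)vinyl ketone
Product: 21 trans-fused hydroazulenone (C3 ketone; C4=C5 alkene; C2–H β; C6–H α; 7α-isopropyl; 8α-OTBS; 10β-methyl; 10α-OTES), via cis-fused enone 20 (not isolated)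
Conditions: FeCl3 (1.05 equiv), CH2Cl2, −50 → −10 °C; aq. NaHCO3; crude product, DBU (0.2 equiv), PhMe, rt
Reagents that add atoms: none
Why: FeCl3 coordinates the C3 carbonyl oxygen and turns the cross-conjugated dienone into a 3-oxidopentadienyl cation, which closes by thermally allowed conrotatory 4π electrocyclisation between C5 and C6 to an oxyallyl cation over C2–C3–C4; the β-silicon effect then directs loss of the trimethylsilyl group from C5, so the alkene appears at C4=C5 only and the iron dienolate is protonated at C2. This is the silicon-directed Nazarov cyclisation of a cycloalkenyl β-silylvinyl ketone, a known reaction type applied to a new substrate. The five-membered ring C2–C3–C4–C5–C6 is closed by this 4π conrotatory electrocyclisation, formally a 5-endo closure between the two alkene termini. C6 is controlled by the neighbouring C7 stereocentre: the sense of conrotation that brings C5 onto the β face of C6, anti to the α isopropyl group and the α C8 silyloxy group behind it, is favoured sterically, so C6–H ends α. C2 is first set by kinetic protonation from the α face, away from the seven-membered ring (cis-fused 20), and is then corrected by DBU under thermodynamic control through the cross-conjugated C2 enolate, whose charge is confined to O and C2 so that the C4=C5 alkene cannot migrate, to the trans-fused epimer expected to be the more stable one for a cyclopentenone fused to a seven-membered ring. The step needs one torquoselectivity and a regiospecific termination; the first is secured by the C7 stereocentre next to the reacting terminus, the second by silicon, and the low temperature with one equivalent of FeCl3 is chosen to keep the tertiary C10 triethylsilyl ether intact.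

Step 12
Reactants: 21 trans-fused hydroazulenone
Product: 22 C3 tosylhydrazone of 21 (C=N geometry not defined)
Conditions: TsNHNH2, AcOH (cat.), EtOH/THF, 50 °C
Reagents that add atoms: p-toluenesulfonyl hydrazide Cc1ccc(S(=O)(=O)NN)cc1
Why: Condensation of the hindered enone with tosylhydrazide under mild acid catalysis gives the α,β-unsaturated tosylhydrazone (hydrazone formation), and any C2 epimerisation through the ene-hydrazine runs toward the same trans-fused thermodynamic isomer.

Step 13
Reactants: 22 C3 tosylhydrazone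
Product: 24 trans-fused C3=C4 alkene with C5H2 (C2–H β; C6–H α; 8α-OTBS; 10α-OTES), via allylic diazene 23 (not isolated)
Conditions: catecholborane, CHCl3, 0 °C; then NaOAc·3H2O, reflux
Reagents that add atoms: none
Why: Reductive 1,3-transposition of an enone tosylhydrazone with catecholborane (Kabalka reduction), in which hydride adds to C3, acetate-induced loss of sulfinate gives the allylic diazene 23, and its retro-ene loss of N2 delivers hydrogen to C5 and moves the alkene to C3=C4 without creating or disturbing a stereocentre.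

Step 14
Reactants: 24 bis-silyl C3=C4 alkene
Product: 25 8α,10α-diol with C3=C4 alkene
Conditions: TBAF (excess), THF, 50 °C
Reagents that add atoms: none
Why: Fluoride-mediated desilylation removes both the secondary TBS and the tertiary TES ether, the alkene and all stereocentres being inert to TBAF.

Step 15
Reactants: 26 isovanillic acid
Product: 28 3-(benzyloxy)-4-methoxybenzoic acid, via benzyl ester 27 (not isolated)
Conditions: BnBr, K2CO3, DMF, 60 °C; then NaOH, MeOH/H2O, 65 °C; then HCl
Reagents that add atoms: benzyl bromide BrCc1ccccc1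
Why: Williamson benzylation of both the phenol and the carboxylate followed by saponification of the benzyl ester in the same flask gives the O-benzyl acid, the aryl benzyl ether being stable to hydroxide.

Step 16
Reactants: 25 8α,10α-diol; 28 3-(benzyloxy)-4-methoxybenzoic acid
Product: 30 C8 3-(benzyloxy)-4-methoxybenzoate of 25 (free 10α-OH; C3=C4 alkene), via mixed anhydride 29 (not isolated)
Conditions: 28, 2,4,6-trichlorobenzoyl chloride, Et3N, PhMe, rt; then 25, DMAP, rt → 50 °C
Reagents that add atoms: none
Why: Yamaguchi esterification through the mixed anhydride 29 and DMAP acylates the secondary C8 hydroxyl with retention at C8, while the tertiary C10 hydroxyl is too hindered to react.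

Step 17
Reactants: 30 C8 ester with C3=C4 alkene
Product: 31 3α,4α-epoxide of 30 (O-benzyl ether of the target)
Conditions: VO(acac)2 (10 mol %), t-BuOOH (decane solution), CH2Cl2, 0 °C → rt
Reagents that add atoms: tert-butyl hydroperoxide CC(C)(C)OO
Why: Vanadium-catalysed hydroxyl-directed epoxidation with tert-butyl hydroperoxide, known for homoallylic and bishomoallylic alcohols, in which the α-oriented C10 alkoxide binds the vanadium peroxide and delivers oxygen to the α face of C3=C4, setting C3 and C4 together, while the cis relation of hydroxyl and oxirane prevents backside opening of the epoxide by that hydroxyl.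

Step 18
Reactants: 31 O-benzyl epoxide
Product: 32 CNP0106636.1 (target)
Conditions: H2 (1 atm), 10% Pd/C, EtOAc, rt
Reagents that add atoms: none
Why: Hydrogenolysis of the aryl benzyl ether over Pd/C under neutral conditions frees the phenol, while the aliphatic trisubstituted oxirane, the benzoate ester and the tertiary alcohol are not reduced.

Compound list
1 | (R)-linalool, (3R)-3,7-dimethylocta-1,6-dien-3-ol | C=C[C@](C)(O)CCC=C(C)C | starting material
2 | (3R)-3,7-dimethyl-3-(triethylsilyloxy)octa-1,6-diene | C=C[C@](C)(O[Si](CC)(CC)CC)CCC=C(C)C | intermediate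
3 | B-[(3S)-3,7-dimethyl-3-(triethylsilyloxy)oct-6-enyl]-9-borabicyclo[3.3.1]nonane | C1CC2CCCC(C1)B2CC[C@](C)(O[Si](CC)(CC)CC)CCC=C(C)C | intermediate
4 | (3R)-3,7-dimethyl-3-(triethylsilyloxy)oct-6-en-1-ol | OCC[C@](C)(O[Si](CC)(CC)CC)CCC=C(C)C | intermediate
5 | (3R)-3,7-dimethyl-3-(triethylsilyloxy)oct-6-enal | O=CC[C@](C)(O[Si](CC)(CC)CC)CCC=C(C)C | intermediate
6 | trans-4-methylpent-2-ene | C/C=C/C(C)C | starting material
7 | (−)-B-methoxydiisopinocampheylborane (from (+)-α-pinene) | COB([C@@H]1C[C@@H]2C[C@H]([C@H]1C)C2(C)C)[C@@H]1C[C@@H]2C[C@H]([C@H]1C)C2(C)C | starting material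
8 | (E)-(4-methylpent-2-enyl)potassium | [K]C/C=C/C(C)C | intermediate
9 | (E)-(4-methylpent-2-enyl)diisopinocampheylborane | CC(C)/C=C/CB([C@@H]1C[C@@H]2C[C@H]([C@H]1C)C2(C)C)[C@@H]1C[C@@H]2C[C@H]([C@H]1C)C2(C)C | intermediate
10 | (3S,4R,6R)-6,10-dimethyl-3-(propan-2-yl)-6-(triethylsilyloxy)undeca-1,9-dien-4-ol | CC(C)=CCC[C@@](C)(O[Si](CC)(CC)CC)C[C@@H](O)[C@H](C=C)C(C)C | intermediate
11 | (3S,4R,6R)-4-(tert-butyldimethylsilyloxy)-6,10-dimethyl-3-(propan-2-yl)-6-(triethylsilyloxy)undeca-1,9-diene | CC(C)=CCC[C@@](C)(O[Si](CC)(CC)CC)C[C@@H](O[Si](C)(C)C(C)(C)C)[C@H](C=C)C(C)C | intermediate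
12 | (4R,6R,7S)-6-(tert-butyldimethylsilyloxy)-4-methyl-7-(propan-2-yl)-4-(triethylsilyloxy)non-8-enal | O=CCC[C@@](C)(O[Si](CC)(CC)CC)C[C@@H](O[Si](C)(C)C(C)(C)C)[C@H](C=C)C(C)C | intermediate
13 | (4R,6R,7S)-6-(tert-butyldimethylsilyloxy)-4-methyl-2-methylidene-7-(propan-2-yl)-4-(triethylsilyloxy)non-8-enal | C=C(C=O)C[C@@](C)(O[Si](CC)(CC)CC)C[C@@H](O[Si](C)(C)C(C)(C)C)[C@H](C=C)C(C)C | intermediate
14 | (3S,4R,6R)-4-(tert-butyldimethylsilyloxy)-6-methyl-3-(propan-2-yl)-6-(triethylsilyloxy)cyclohept-1-ene-1-carbaldehyde (C2-formylcycloheptene; C2=C6) | CC(C)(C)[Si](C)(C)O[C@@H]1C[C@](C)(O[Si](CC)(CC)CC)CC(C=O)=C[C@@H]1C(C)C | intermediate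
15 | 1-(trimethylsilyl)propyne | CC#C[Si](C)(C)C | starting material
16 | diisopropoxy[η2-1-(trimethylsilyl)propyne]titanium (titanacyclopropene) | CC1=C([Si](C)(C)C)[Ti]1(OC(C)C)OC(C)C | intermediate
17 | oxatitanacyclopentene from 14 and 16 (ring Ti–O–C3–C4(Me)=C5(SiMe3)) | CC(C)(C)[Si](C)(C)O[C@@H]1C[C@](C)(O[Si](CC)(CC)CC)CC(C2O[Ti](OC(C)C)(OC(C)C)C([Si](C)(C)C)=C2C)=C[C@@H]1C(C)C | intermediate
18 | (E)-1-[(3S,4R,6R)-4-(tert-butyldimethylsilyloxy)-6-methyl-3-(propan-2-yl)-6-(triethylsilyloxy)cyclohept-1-en-1-yl]-2-methyl-3-(trimethylsilyl)prop-2-en-1-ol (both carbinol epimers) | CC(C)(C)[Si](C)(C)O[C@@H]1C[C@](C)(O[Si](CC)(CC)CC)CC(C(O)/C(C)=C/[Si](C)(C)C)=C[C@@H]1C(C)C | intermediate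
19 | (E)-1-[(3S,4R,6R)-4-(tert-butyldimethylsilyloxy)-6-methyl-3-(propan-2-yl)-6-(triethylsilyloxy)cyclohept-1-en-1-yl]-2-methyl-3-(trimethylsilyl)prop-2-en-1-one (Nazarov precursor) | CC(C)(C)[Si](C)(C)O[C@@H]1C[C@](C)(O[Si](CC)(CC)CC)CC(C(=O)/C(C)=C/[Si](C)(C)C)=C[C@@H]1C(C)C | intermediate
20 | cis-fused hydroazulenone (C3 ketone; C4=C5; C2–H α; C6–H α; 7α-isopropyl; 8α-OTBS; 10β-methyl; 10α-OTES) | CC(C)(C)[Si](C)(C)O[C@@H]1C[C@](C)(O[Si](CC)(CC)CC)C[C@@H]2[C@@H](C=C(C)C2=O)[C@@H]1C(C)C | intermediate
21 | trans-fused hydroazulenone (as 20 but C2–H β) | CC(C)(C)[Si](C)(C)O[C@@H]1C[C@](C)(O[Si](CC)(CC)CC)C[C@H]2[C@@H](C=C(C)C2=O)[C@@H]1C(C)C | intermediate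
22 | C3 tosylhydrazone of 21 | CC(C)(C)[Si](C)(C)O[C@@H]1C[C@](C)(O[Si](CC)(CC)CC)C[C@H]2[C@@H](C=C(C)C2=NNS(=O)(=O)c3ccc(C)cc3)[C@@H]1C(C)C | intermediate
23 | allylic diazene (C3–N=NH, both C3 epimers; C4=C5) | CC(C)(C)[Si](C)(C)O[C@@H]1C[C@](C)(O[Si](CC)(CC)CC)C[C@H]2[C@@H](C=C(C)C2N=N)[C@@H]1C(C)C | intermediate
24 | trans-fused C3=C4 alkene (C5H2; 8α-OTBS; 10α-OTES) | CC(C)(C)[Si](C)(C)O[C@@H]1C[C@](C)(O[Si](CC)(CC)CC)C[C@H]2[C@@H](CC(C)=C2)[C@@H]1C(C)C | intermediate
25 | 8α,10α-diol with C3=C4 alkene | O[C@@H]1C[C@](C)(O)C[C@H]2[C@@H](CC(C)=C2)[C@@H]1C(C)C | intermediate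
26 | isovanillic acid | COc1ccc(C(=O)O)cc1O | starting material
27 | benzyl 3-(benzyloxy)-4-methoxybenzoate | COc1ccc(C(=O)OCc2ccccc2)cc1OCc1ccccc1 | intermediate
28 | 3-(benzyloxy)-4-methoxybenzoic acid | COc1ccc(C(=O)O)cc1OCc1ccccc1 | intermediate
29 | 3-(benzyloxy)-4-methoxybenzoic 2,4,6-trichlorobenzoic anhydride | COc1ccc(C(=O)OC(=O)c2c(Cl)cc(Cl)cc2Cl)cc1OCc1ccccc1 | intermediate
30 | C8 3-(benzyloxy)-4-methoxybenzoate of 25 | COc1ccc(C(=O)O[C@@H]2C[C@](C)(O)C[C@H]3[C@@H](CC(C)=C3)[C@@H]2C(C)C)cc1OCc1ccccc1 | intermediate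
31 | 3α,4α-epoxide of 30 (O-benzyl ether of the target) | COc1ccc(C(=O)O[C@@H]2C[C@](C)(O)C[C@H]3[C@@H](C[C@@]4(C)O[C@@H]34)[C@@H]2C(C)C)cc1OCc1ccccc1 | intermediate
32 | CNP0106636.1 | COc1ccc(C(=O)O[C@@H]2C[C@](C)(O)C[C@H]3[C@@H](C[C@@]4(C)O[C@@H]34)[C@@H]2C(C)C)cc1O | target

Total step count: 18. Longest linear sequence: 17 steps from (R)-linalool (steps 1–14 and 16–18); step 15 is a one-step side branch.

Steps most likely to fail

Step 11 (key step). The Lewis acid may ionise or cleave the tertiary C10 silyl ether, the conrotation may lose its bias so that C5 also adds syn to the isopropyl group, or the vinylsilane may be protodesilylated before the ring closes. The equilibration half of the step is thermodynamic, and a cis-fused remainder would be resubjected to DBU. The fallback builds the same cyclopentenone by a 1,4-dicarbonyl aldol annulation; it sets out from aldehyde 14 and comes back at 21. Ethylmagnesium bromide adds to 14 to give the ethyl carbinol F1, and Dess–Martin oxidation gives the cycloheptenyl ethyl ketone F2. Copper-catalysed conjugate addition of vinylmagnesium bromide (CuBr·SMe2, THF, −40 °C), expected at C6 anti to the C7 isopropyl group, gives the 6β-vinyl ketone F3. Ozonolysis with PPh3 work-up gives the keto aldehyde F4, whose intramolecular aldol condensation (KOH, MeOH) between C4 and the C5 aldehyde closes the 2-methylcyclopentenone and equilibrates C2, giving 21.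

Step 17. Oxygen may be delivered to the β face, or to both faces, because the directing hydroxyl sits three bonds from C3 on a flexible seven-membered ring and the undirected reagent prefers the face away from C1. The fallback inverts the facial outcome through a halohydrin; it sets out from the bis-silyl alkene 24 and comes back at 31. N-Bromosuccinimide in aqueous THF should form the bromonium ion on the sterically preferred β face, and water opens it at the tertiary C4 from the α face to give the bromohydrin F5 (3β-Br, 4α-OH). K2CO3 in MeOH closes the oxirane with inversion at C3 to the α-epoxide F6, TBAF gives the epoxy diol F7, and Yamaguchi esterification of F7 with acid 28 gives 31.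

Step 8. Initiation at the hindered, allylically branched C6 vinyl group may be slow and the electron-poor 2-methylidene aldehyde may engage unproductively, so that dimers form or the catalyst decays before the trisubstituted alkene is closed. The fallback closes the ring by an aldol condensation; it sets out from diene 11 and comes back at 14. Exhaustive ozonolysis of 11 (O3 to the blue end-point, then PPh3) gives the dialdehyde F8. Dibenzylammonium trifluoroacetate in PhMe at 50 °C forms the enamine at the unhindered C3 aldehyde, which attacks the C6 aldehyde; dehydration gives 14. The α-branched C6 aldehyde is reluctant to form an enamine, which protects C7 from epimerisation and the C8 silyloxy group from β-elimination.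

Further compounds
F1 | step 11 | 1-[(3S,4R,6R)-4-(tert-butyldimethylsilyloxy)-6-methyl-3-(propan-2-yl)-6-(triethylsilyloxy)cyclohept-1-en-1-yl]propan-1-ol (both carbinol epimers) | CC(C)(C)[Si](C)(C)O[C@@H]1C[C@](C)(O[Si](CC)(CC)CC)CC(C(O)CC)=C[C@@H]1C(C)C
F2 | step 11 | 1-[(3S,4R,6R)-4-(tert-butyldimethylsilyloxy)-6-methyl-3-(propan-2-yl)-6-(triethylsilyloxy)cyclohept-1-en-1-yl]propan-1-one | CC(C)(C)[Si](C)(C)O[C@@H]1C[C@](C)(O[Si](CC)(CC)CC)CC(C(=O)CC)=C[C@@H]1C(C)C
F3 | step 11 | 6β-vinyl cycloheptyl ethyl ketone (C2 epimers; 7α-isopropyl; 8α-OTBS; 10α-OTES) | CC(C)(C)[Si](C)(C)O[C@@H]1C[C@](C)(O[Si](CC)(CC)CC)CC(C(=O)CC)[C@@H](C=C)[C@@H]1C(C)C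
F4 | step 11 | 6β-formyl cycloheptyl ethyl ketone (1,4-keto aldehyde; C2 epimers) | CC(C)(C)[Si](C)(C)O[C@@H]1C[C@](C)(O[Si](CC)(CC)CC)CC(C(=O)CC)[C@@H](C=O)[C@@H]1C(C)C
F5 | step 17 | 3β-bromo-4α-hydroxy derivative of 24 (bromohydrin) | CC(C)(C)[Si](C)(C)O[C@@H]1C[C@](C)(O[Si](CC)(CC)CC)C[C@H]2[C@@H](C[C@@](C)(O)[C@@H]2Br)[C@@H]1C(C)C
F6 | step 17 | 3α,4α-epoxide of 24 (8α-OTBS; 10α-OTES) | CC(C)(C)[Si](C)(C)O[C@@H]1C[C@](C)(O[Si](CC)(CC)CC)C[C@H]2[C@@H](C[C@@]3(C)O[C@@H]23)[C@@H]1C(C)C
F7 | step 17 | 3α,4α-epoxy-8α,10α-diol | O[C@@H]1C[C@](C)(O)C[C@H]2[C@@H](C[C@@]3(C)O[C@@H]23)[C@@H]1C(C)C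
F8 | step 8 | (2R,3R,5R)-3-(tert-butyldimethylsilyloxy)-5-methyl-2-(propan-2-yl)-5-(triethylsilyloxy)octanedial | O=CCC[C@@](C)(O[Si](CC)(CC)CC)C[C@@H](O[Si](C)(C)C(C)(C)C)[C@H](C=O)C(C)C
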